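**Plan** (locants: the chain between the rings is C1–C9, with C2 on pyranone ring A and C8 on pyranone ring B; the arm on ring B is C1'–C5', with C2' on the ring)
Cuts, in retrosynthetic order: the C3' silyl ether; C2–H (from C2=CH2); C3–C4 together with C5=O (aldol union of the two ring-bearing halves, then reduction); C6=C7 (aldol with pentan-3-one, then dehydration); C3'–ethyl; both formylvinyl groups back to the ethyl groups of one symmetrical pyranone, itself cut to pentan-3-one and two propanoyl units.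
Enabling feature: C3(OH)–C4(CH3)–C5(OH), a syn,syn 2-methyl-1,3-diol between ring A and the C6=C7 alkene, is the retron of an ethyl-ketone aldol with in-situ 1,3-syn reduction; C2, C8 and C2', the CH(CH3) carbons on C2/C6 of the 4-pyranone rings, each lie next to a carbinol (C8 next to a temporary one), so each is carried as C=CH2 and set by hydroxyl-directed hydrogenation.
Forward order: both rings arise at once in step 1 (one pyranone serves as ring A and as ring B); then the ring B arm C2'/C3'; then the C6–C7 bond, C8 and the C6=C7 alkene; then union with the ring A acrolein at C3–C4 with C5 reduction in the same flask; then C2; then desilylation.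
Stereochemistry: C3' from catalytic asymmetric Et2Zn addition; the temporary C7 carbinol and C3/C4 from isopinocampheylboron enolates; C5 from the boron aldolate; C2', C8 and C2 from the neighbouring carbinol (anti, directed hydrogenation); the E alkene from elimination.

Key step: step 12

Assumption: (Z)-enol borinates made with (−)-Ipc2BOTf (from (+)-α-pinene) are taken to attack the Si face of an aldehyde, as the related (−)-crotyl(diisopinocampheyl)boranes do, and those from (+)-Ipc2BOTf the Re face; should the sense be the reverse, the two antipodes change places between steps 9 and 12 and nothing else changes.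

Step 1
Reactants: 1 pentan-3-one; 2 propanoic anhydride (2 equiv)
Product: 3 2,6-diethyl-3,5-dimethyl-4H-pyran-4-one
Conditions: polyphosphoric acid, 95 °C
Reagents that add atoms: propanoic anhydride (2), CCC(=O)OC(=O)CC
Why: Acid-mediated double C-acylation of the ketone at both α-carbons and cyclodehydration of the resulting 1,3,5-triketone (a one-pot, three-component γ-pyranone synthesis of the Claisen-acylation type) should give the symmetrical, achiral pyranone that serves as both rings.

Step 2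
Reactants: 3 2,6-diethyl-3,5-dimethyl-4H-pyran-4-one; 4 ethyl formate
Product: 6 rac-2-(6-ethyl-3,5-dimethyl-4-oxo-4H-pyran-2-yl)propanal, via lithium dienolate 5 (not isolated)
Conditions: LiN(SiMe3)2 (1.2 equiv), THF, −78 °C; HCO2Et, −78 → 0 °C; AcOH quench
Reagents that add atoms: ethyl formate (4), CCOC=O
Why: Vinylogous deprotonation of one 2-ethyl CH2 gives the exocyclic dienolate, whose crossed Claisen condensation with the formate puts the formyl group on the side-chain carbon (the ring α-positions are blocked by methyl groups), the released ethoxide turning the acidic product into its enolate so that the reaction stops after one formylation; the new centre is racemic and is erased in step 3.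

Step 3
Reactants: 6 rac-2-(6-ethyl-3,5-dimethyl-4-oxo-4H-pyran-2-yl)propanal
Product: 8 2-(6-ethyl-3,5-dimethyl-4-oxo-4H-pyran-2-yl)prop-2-enal, via alpha-phenylselanyl aldehyde 7 (not isolated)
Conditions: PhSeCl (1.1 equiv), pyridine, CH2Cl2, 0 °C; then NaIO4, THF/MeOH/H2O, 0 → 23 °C
Reagents that add atoms: none
Why: α-Selenenylation of the readily enolised aldehyde, periodate oxidation and selenoxide syn-elimination, which can only take a hydrogen from the methyl group, should give the 2-pyranyl acrolein, an aldehyde with no α-hydrogen and no stereocentre (used fresh, since 2-aryl acroleins tend to dimerise).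

Step 4
Reactants: 8 2-(6-ethyl-3,5-dimethyl-4-oxo-4H-pyran-2-yl)prop-2-enal; 9 diethylzinc
Product: 10 2-ethyl-6-[(3S)-3-hydroxypent-1-en-2-yl]-3,5-dimethyl-4H-pyran-4-one
Conditions: Et2Zn (2 equiv), (2S)-(−)-3-exo-(dimethylamino)isoborneol (8 mol %), toluene, 0 °C; then 1 M HCl, 0 °C
Reagents that add atoms: diethylzinc (9), CC[Zn]CC
Why: Amino-alcohol-catalysed enantioselective 1,2-addition of a dialkylzinc to an aldehyde, in which the zinc aminoalkoxide delivers ethyl to the face that gives (S)-carbinols from aryl and 2-substituted alkenyl aldehydes, sets C3'.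

Step 5
Reactants: 10 2-ethyl-6-[(3S)-3-hydroxypent-1-en-2-yl]-3,5-dimethyl-4H-pyran-4-one
Product: 11 2-ethyl-6-[(2S,3S)-3-hydroxypentan-2-yl]-3,5-dimethyl-4H-pyran-4-one
Conditions: H2 (30 bar), [Rh(nbd)(dppb)]BF4 (5 mol %; nbd = norbornadiene, dppb = 1,4-bis(diphenylphosphino)butane), CH2Cl2, 23 °C
Reagents that add atoms: none
Why: Hydroxyl-directed homogeneous hydrogenation of a 1,1-disubstituted allylic alcohol with a cationic rhodium diphosphine catalyst, in which the rhodium-bound C3' hydroxyl and minimised allylic strain fix the face of hydrogen delivery, should set C2' anti to the hydroxyl, that is (2'S,3'S).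

Step 6
Reactants: 11 2-ethyl-6-[(2S,3S)-3-hydroxypentan-2-yl]-3,5-dimethyl-4H-pyran-4-one; 12 tert-butyl(chloro)dimethylsilane
Product: 13 2-[(2S,3S)-3-(tert-butyldimethylsilyloxy)pentan-2-yl]-6-ethyl-3,5-dimethyl-4H-pyran-4-one
Conditions: TBSCl, imidazole, DMF, 40 °C
Reagents that add atoms: tert-butyl(chloro)dimethylsilane (12), CC(C)(C)[Si](C)(C)Cl
Why: Imidazole-promoted silylation masks the only hydroxyl as a TBS ether that should survive the amide base, boron triflate, borohydride, peroxide and mesylation steps and is removed last.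

Step 7
Reactants: 13 2-[(2S,3S)-3-(tert-butyldimethylsilyloxy)pentan-2-yl]-6-ethyl-3,5-dimethyl-4H-pyran-4-one; 4 ethyl formate
Product: 15 2-{6-[(2S,3S)-3-(tert-butyldimethylsilyloxy)pentan-2-yl]-3,5-dimethyl-4-oxo-4H-pyran-2-yl}propanal (both epimers at the formyl-bearing carbon), via lithium dienolate 14 (not isolated)
Conditions: LiN(SiMe3)2 (1.2 equiv), THF, −78 °C; HCO2Et, −78 → 0 °C; AcOH quench
Reagents that add atoms: ethyl formate (4), CCOC=O
Why: The same dienolate Claisen formylation as in step 2, in which kinetic deprotonation should occur at the unbranched ethyl CH2 and not at the hindered C2' methine, so that C2' keeps its configuration; the new centre is erased in step 8.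

Step 8
Reactants: 15 2-{6-[(2S,3S)-3-(tert-butyldimethylsilyloxy)pentan-2-yl]-3,5-dimethyl-4-oxo-4H-pyran-2-yl}propanal
Product: 17 2-{6-[(2S,3S)-3-(tert-butyldimethylsilyloxy)pentan-2-yl]-3,5-dimethyl-4-oxo-4H-pyran-2-yl}prop-2-enal, via alpha-phenylselanyl aldehyde 16 (not isolated)
Conditions: PhSeCl (1.1 equiv), pyridine, CH2Cl2, 0 °C; then NaIO4, THF/MeOH/H2O, 0 → 23 °C
Reagents that add atoms: none
Why: α-Selenenylation and selenoxide syn-elimination as in step 3, with pyridine buffering the acid so that the silyl ether is kept, should give the second 2-pyranyl acrolein.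

Step 9
Reactants: 17 2-{6-[(2S,3S)-3-(tert-butyldimethylsilyloxy)pentan-2-yl]-3,5-dimethyl-4-oxo-4H-pyran-2-yl}prop-2-enal; 1 pentan-3-one
Product: 19 (4S,5S)-6-{6-[(2S,3S)-3-(tert-butyldimethylsilyloxy)pentan-2-yl]-3,5-dimethyl-4-oxo-4H-pyran-2-yl}-5-hydroxy-4-methylhept-6-en-3-one, via Z-enol borinate 18 (not isolated)
Conditions: pentan-3-one (2 equiv), (−)-Ipc2BOTf (2.4 equiv), i-Pr2NEt (3 equiv), CH2Cl2, −78 °C; 17, −78 → −20 °C; then MeOH, pH 7 buffer, 30% H2O2, 0 °C
Reagents that add atoms: none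
Why: Diisopinocampheylboron-mediated asymmetric aldol of an ethyl ketone with a 2-substituted acrolein, in which boron triflate and hindered amine give the (Z)-enol borinate, a closed six-membered chair transition state gives the syn adduct and the (−)-isopinocampheyl ligands select the aldehyde Si face, so that the temporary C7 carbinol (needed only to steer step 10) has the configuration shown, C2'/C3' on the far side of ring B being without influence.

Step 10
Reactants: 19 (4S,5S)-6-{6-[(2S,3S)-3-(tert-butyldimethylsilyloxy)pentan-2-yl]-3,5-dimethyl-4-oxo-4H-pyran-2-yl}-5-hydroxy-4-methylhept-6-en-3-one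
Product: 20 (4S,5R,6S)-6-{6-[(2S,3S)-3-(tert-butyldimethylsilyloxy)pentan-2-yl]-3,5-dimethyl-4-oxo-4H-pyran-2-yl}-5-hydroxy-4-methylheptan-3-one
Conditions: H2 (30 bar), [Rh(nbd)(dppb)]BF4 (5 mol %), CH2Cl2, 23 °C
Reagents that add atoms: none
Why: Hydroxyl-directed hydrogenation as in step 5, now steered by the temporary C7 hydroxyl, should set C8 anti to it, which is the (S) configuration required in the target.

Step 11
Reactants: 20 (4S,5R,6S)-6-{6-[(2S,3S)-3-(tert-butyldimethylsilyloxy)pentan-2-yl]-3,5-dimethyl-4-oxo-4H-pyran-2-yl}-5-hydroxy-4-methylheptan-3-one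
Product: 22 (4E,6S)-6-{6-[(2S,3S)-3-(tert-butyldimethylsilyloxy)pentan-2-yl]-3,5-dimethyl-4-oxo-4H-pyran-2-yl}-4-methylhept-4-en-3-one, via beta-mesyloxy ketone 21 (not isolated)
Conditions: MsCl (1.5 equiv), Et3N (5 equiv), CH2Cl2, 0 → 23 °C
Reagents that add atoms: none
Why: Mesylation of the β-hydroxy ketone and E1cB elimination through the ketone enolate (the C6 hydrogen α to the ketone is more acidic than the C8 hydrogen next to ring B, and the syn-aldol mesylate is also set up for anti-periplanar loss to the same isomer) should give the (E)-enone, erasing the auxiliary centres C6 and C7 while the mild amine base leaves C8 untouched.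

Step 12
Reactants: 22 (4E,6S)-6-{6-[(2S,3S)-3-(tert-butyldimethylsilyloxy)pentan-2-yl]-3,5-dimethyl-4-oxo-4H-pyran-2-yl}-4-methylhept-4-en-3-one; 8 2-(6-ethyl-3,5-dimethyl-4-oxo-4H-pyran-2-yl)prop-2-enal
Product: 25 2-[(3R,4S,5S,6E,8S)-8-{6-[(2S,3S)-3-(tert-butyldimethylsilyloxy)pentan-2-yl]-3,5-dimethyl-4-oxo-4H-pyran-2-yl}-3,5-dihydroxy-4,6-dimethylnona-1,6-dien-2-yl]-6-ethyl-3,5-dimethyl-4H-pyran-4-one, via Z-enol borinate 23 (not isolated), via boron aldolate 24 (not isolated)
Conditions: 22, (+)-Ipc2BOTf (2.5 equiv), i-Pr2NEt (3.5 equiv), CH2Cl2, −78 °C; 8 (1.5 equiv), −78 → −20 °C; LiBH4 (THF solution, excess), −78 °C; then MeOH, pH 7 buffer, 30% H2O2, 0 °C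
Reagents that add atoms: none
Why: (+)-Ipc2BOTf and i-Pr2NEt enolise ketone 22 at its only α-CH2 to the (Z)-enol borinate 23, which adds to the carbonyl of the non-enolisable acrolein 8 through a closed six-membered Zimmerman–Traxler chair to give boron aldolate 24, and LiBH4 then reduces the boron-chelated C5 ketone of 24 before oxidative work-up frees the diol. The closest known reaction type is the dialkylboron-mediated aldol of an ethyl ketone with in-situ borohydride reduction of the boron aldolate to a 1,3-syn diol (one-pot aldol/reduction), here run with chiral isopinocampheyl ligands. No ring of the product is closed; the only rings involved are the chair transition state and the six-membered O–B–O chelate that is reduced. C4 and C3 arise together: the (Z)-enolate geometry in the chair enforces the 3,4-syn relationship and the isopinocampheyl ligands select the Re face of the aldehyde, giving (3R) with the matching C4 configuration (4S in 25, 4R by the sequence rules once C2 is saturated), the nearest existing centre, C8, being too remote to interfere. C5 is set by external hydride attack on the half-chair boron chelate, in which the C3 substituent is pseudo-equatorial, from the face that leads to the chair-like product, giving the 1,3-syn diol (5S). The step needs α'-deprotonation of 22 and not deprotonation at C8, 1,2-addition to the enal, 1,2-reduction of the enone and no loss of configuration in the aldehyde partner; these are secured by soft enolisation of the boron-complexed ketone at −78 °C (its other α-carbon is the sp2 C6), by activation of the C5 carbonyl within the boron chelate, and by carrying C2 of 8 as C=CH2 so that the aldehyde has neither an α-hydrogen nor a stereocentre.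

Step 13
Reactants: 25 2-[(3R,4S,5S,6E,8S)-8-{6-[(2S,3S)-3-(tert-butyldimethylsilyloxy)pentan-2-yl]-3,5-dimethyl-4-oxo-4H-pyran-2-yl}-3,5-dihydroxy-4,6-dimethylnona-1,6-dien-2-yl]-6-ethyl-3,5-dimethyl-4H-pyran-4-one
Product: 26 2-[(2R,3R,4R,5S,6E,8S)-8-{6-[(2S,3S)-3-(tert-butyldimethylsilyloxy)pentan-2-yl]-3,5-dimethyl-4-oxo-4H-pyran-2-yl}-3,5-dihydroxy-4,6-dimethylnon-6-en-2-yl]-6-ethyl-3,5-dimethyl-4H-pyran-4-one
Conditions: H2 (30 bar), [Rh(nbd)(dppb)]BF4 (10 mol %), CH2Cl2, 23 °C, stopped after one equivalent of H2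
Reagents that add atoms: none
Why: Hydroxyl-directed hydrogenation as in steps 5 and 10, in which the C3 hydroxyl, allylic to the 1,1-disubstituted C2=CH2 bond, binds the cationic rhodium centre and steers hydrogen to the face that gives the 2,3-anti relationship, (2R), while the trisubstituted and more hindered C6=C7 bond should react far more slowly.

Step 14
Reactants: 26 2-[(2R,3R,4R,5S,6E,8S)-8-{6-[(2S,3S)-3-(tert-butyldimethylsilyloxy)pentan-2-yl]-3,5-dimethyl-4-oxo-4H-pyran-2-yl}-3,5-dihydroxy-4,6-dimethylnon-6-en-2-yl]-6-ethyl-3,5-dimethyl-4H-pyran-4-one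
Product: 27 2-[(2R,3R,4R,5S,6E,8S)-3,5-dihydroxy-8-{6-[(2S,3S)-3-hydroxypentan-2-yl]-3,5-dimethyl-4-oxo-4H-pyran-2-yl}-4,6-dimethylnon-6-en-2-yl]-6-ethyl-3,5-dimethyl-4H-pyran-4-one (CNP0408419.10)
Conditions: HF·pyridine, pyridine, THF, 0 → 23 °C
Reagents that add atoms: none
Why: Fluoride cleavage of the secondary TBS ether under pyridine-buffered, non-basic conditions should free the C3' hydroxyl without touching the base-sensitive CH(CH3) centres next to the rings or the allylic C5 alcohol, giving the target.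

**Compound list**
1 | pentan-3-one | CCC(=O)CC | starting material
2 | propanoic anhydride | CCC(=O)OC(=O)CC | starting material
3 | 2,6-diethyl-3,5-dimethyl-4H-pyran-4-one | CCc1oc(CC)c(C)c(=O)c1C | intermediate
4 | ethyl formate | CCOC=O | starting material
5 | lithium 6-ethyl-2-ethylidene-3,5-dimethyl-2H-pyran-4-olate (dienolate of 3) | [Li+].CC=C1OC(CC)=C(C)C([O-])=C1C | intermediate (not isolated)
6 | rac-2-(6-ethyl-3,5-dimethyl-4-oxo-4H-pyran-2-yl)propanal | CCc1oc(C(C)C=O)c(C)c(=O)c1C | intermediate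
7 | rac-2-(6-ethyl-3,5-dimethyl-4-oxo-4H-pyran-2-yl)-2-(phenylselanyl)propanal | CCc1oc(C(C)(C=O)[Se]c2ccccc2)c(C)c(=O)c1C | intermediate (not isolated)
8 | 2-(6-ethyl-3,5-dimethyl-4-oxo-4H-pyran-2-yl)prop-2-enal | CCc1oc(C(=C)C=O)c(C)c(=O)c1C | intermediate
9 | diethylzinc | CC[Zn]CC | starting material
10 | 2-ethyl-6-[(3S)-3-hydroxypent-1-en-2-yl]-3,5-dimethyl-4H-pyran-4-one | CC[C@H](O)C(=C)c1oc(CC)c(C)c(=O)c1C | intermediate
11 | 2-ethyl-6-[(2S,3S)-3-hydroxypentan-2-yl]-3,5-dimethyl-4H-pyran-4-one | CCc1oc([C@@H](C)[C@@H](O)CC)c(C)c(=O)c1C | intermediate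
12 | tert-butyl(chloro)dimethylsilane | CC(C)(C)[Si](C)(C)Cl | starting material
13 | 2-[(2S,3S)-3-(tert-butyldimethylsilyloxy)pentan-2-yl]-6-ethyl-3,5-dimethyl-4H-pyran-4-one | CCc1oc([C@@H](C)[C@@H](O[Si](C)(C)C(C)(C)C)CC)c(C)c(=O)c1C | intermediate
14 | lithium dienolate of 13 (2-ethylidene-2H-pyran-4-olate) | [Li+].CC=C1OC([C@@H](C)[C@@H](O[Si](C)(C)C(C)(C)C)CC)=C(C)C([O-])=C1C | intermediate (not isolated)
15 | 2-{6-[(2S,3S)-3-(tert-butyldimethylsilyloxy)pentan-2-yl]-3,5-dimethyl-4-oxo-4H-pyran-2-yl}propanal (both epimers at C2 of the propanal) | O=CC(C)c1oc([C@@H](C)[C@@H](O[Si](C)(C)C(C)(C)C)CC)c(C)c(=O)c1C | intermediate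
16 | 2-{6-[(2S,3S)-3-(tert-butyldimethylsilyloxy)pentan-2-yl]-3,5-dimethyl-4-oxo-4H-pyran-2-yl}-2-(phenylselanyl)propanal | O=CC(C)([Se]c1ccccc1)c1oc([C@@H](C)[C@@H](O[Si](C)(C)C(C)(C)C)CC)c(C)c(=O)c1C | intermediate (not isolated)
17 | 2-{6-[(2S,3S)-3-(tert-butyldimethylsilyloxy)pentan-2-yl]-3,5-dimethyl-4-oxo-4H-pyran-2-yl}prop-2-enal | C=C(C=O)c1oc([C@@H](C)[C@@H](O[Si](C)(C)C(C)(C)C)CC)c(C)c(=O)c1C | intermediate
18 | (Z)-pent-2-en-3-yl bis[(−)-isopinocampheyl]borinate | C/C=C(/CC)OB([C@@H]1C[C@@H]2C[C@H]([C@H]1C)C2(C)C)[C@@H]1C[C@@H]2C[C@H]([C@H]1C)C2(C)C | intermediate (not isolated)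
19 | (4S,5S)-6-{6-[(2S,3S)-3-(tert-butyldimethylsilyloxy)pentan-2-yl]-3,5-dimethyl-4-oxo-4H-pyran-2-yl}-5-hydroxy-4-methylhept-6-en-3-one | CCC(=O)[C@@H](C)[C@H](O)C(=C)c1oc([C@@H](C)[C@@H](O[Si](C)(C)C(C)(C)C)CC)c(C)c(=O)c1C | intermediate
20 | (4S,5R,6S)-6-{6-[(2S,3S)-3-(tert-butyldimethylsilyloxy)pentan-2-yl]-3,5-dimethyl-4-oxo-4H-pyran-2-yl}-5-hydroxy-4-methylheptan-3-one | CCC(=O)[C@@H](C)[C@H](O)[C@H](C)c1oc([C@@H](C)[C@@H](O[Si](C)(C)C(C)(C)C)CC)c(C)c(=O)c1C | intermediate
21 | methanesulfonate of 20 at the C5 hydroxyl of the heptanone | CCC(=O)[C@@H](C)[C@H](OS(C)(=O)=O)[C@H](C)c1oc([C@@H](C)[C@@H](O[Si](C)(C)C(C)(C)C)CC)c(C)c(=O)c1C | intermediate (not isolated)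
22 | (4E,6S)-6-{6-[(2S,3S)-3-(tert-butyldimethylsilyloxy)pentan-2-yl]-3,5-dimethyl-4-oxo-4H-pyran-2-yl}-4-methylhept-4-en-3-one | CCC(=O)/C(C)=C/[C@H](C)c1oc([C@@H](C)[C@@H](O[Si](C)(C)C(C)(C)C)CC)c(C)c(=O)c1C | intermediate
23 | (Z)-enol bis[(+)-isopinocampheyl]borinate of 22 (2Z,4E-dienyl borinate) | C/C=C(\OB([C@H]1C[C@H]2C[C@@H]([C@@H]1C)C2(C)C)[C@H]1C[C@H]2C[C@@H]([C@@H]1C)C2(C)C)/C(C)=C/[C@H](C)c1oc([C@@H](C)[C@@H](O[Si](C)(C)C(C)(C)C)CC)c(C)c(=O)c1C | intermediate (not isolated)
24 | bis[(+)-isopinocampheyl]boron aldolate (C3–O–B) of the 3,4-syn aldol adduct of 22 and 8 | CCc1oc(C(=C)[C@H](OB([C@H]3C[C@H]4C[C@@H]([C@@H]3C)C4(C)C)[C@H]3C[C@H]4C[C@@H]([C@@H]3C)C4(C)C)[C@@H](C)C(=O)/C(C)=C/[C@H](C)c2oc([C@@H](C)[C@@H](O[Si](C)(C)C(C)(C)C)CC)c(C)c(=O)c2C)c(C)c(=O)c1C | intermediate (not isolated)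
25 | 2-[(3R,4S,5S,6E,8S)-8-{6-[(2S,3S)-3-(tert-butyldimethylsilyloxy)pentan-2-yl]-3,5-dimethyl-4-oxo-4H-pyran-2-yl}-3,5-dihydroxy-4,6-dimethylnona-1,6-dien-2-yl]-6-ethyl-3,5-dimethyl-4H-pyran-4-one | CCc1oc(C(=C)[C@H](O)[C@@H](C)[C@H](O)/C(C)=C/[C@H](C)c2oc([C@@H](C)[C@@H](O[Si](C)(C)C(C)(C)C)CC)c(C)c(=O)c2C)c(C)c(=O)c1C | intermediate
26 | 2-[(2R,3R,4R,5S,6E,8S)-8-{6-[(2S,3S)-3-(tert-butyldimethylsilyloxy)pentan-2-yl]-3,5-dimethyl-4-oxo-4H-pyran-2-yl}-3,5-dihydroxy-4,6-dimethylnon-6-en-2-yl]-6-ethyl-3,5-dimethyl-4H-pyran-4-one | CCc1oc([C@H](C)[C@H](O)[C@@H](C)[C@H](O)/C(C)=C/[C@H](C)c2oc([C@@H](C)[C@@H](O[Si](C)(C)C(C)(C)C)CC)c(C)c(=O)c2C)c(C)c(=O)c1C | intermediate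
27 | 2-[(2R,3R,4R,5S,6E,8S)-3,5-dihydroxy-8-{6-[(2S,3S)-3-hydroxypentan-2-yl]-3,5-dimethyl-4-oxo-4H-pyran-2-yl}-4,6-dimethylnon-6-en-2-yl]-6-ethyl-3,5-dimethyl-4H-pyran-4-one | CCc1oc([C@H](C)[C@H](O)[C@@H](C)[C@H](O)/C(C)=C/[C@H](C)c2oc([C@@H](C)[C@@H](O)CC)c(C)c(=O)c2C)c(C)c(=O)c1C | target

**Count**
Total steps: 14. Longest linear sequence: 14 steps (steps 1–14; aldehyde 8 from step 3 is used in step 4 and again in step 12).

**Steps most likely to fail**

Step 12. What may go wrong: coordination of the boron triflate to the two pyranone carbonyl groups may leave enolisation incomplete; facial control by the isopinocampheyl ligands on this hindered enal may be weak or run in the opposite sense; hydride may be delivered in a conjugate manner to the 2-vinylpyranone during the in-flask reduction; and deprotonation at C8–H may compete with α'-enolisation. Fallback, setting out from 22 and coming back at 25: ketone 22 is converted into its (Z)-trimethylsilyl enol ether F1 (LiN(SiMe3)2, Me3SiCl, THF, −78 °C). F1 is united with 8 in a catalytic asymmetric Mukaiyama aldol reaction under the tartaric-acid-derived (acyloxy)borane Lewis acid made from BH3·THF and mono(2,6-diisopropoxybenzoyl)tartaric acid (open transition state, syn-selective with enals whatever the enol ether geometry, catalyst antipode chosen for the 3R carbinol). Acid work-up gives the hydroxy enone F2, and a separate Narasaka–Prasad reduction (Et2BOMe, NaBH4, THF/MeOH, −78 °C) then gives 25.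

Step 13. What may go wrong: the C5 hydroxyl may direct hydrogenation of the C6=C7 bond; two-point binding of the syn-1,3-diol to rhodium may erode facial selectivity at C2; the allylic alcohol may isomerise to the C3 ketone; the pyranone carbonyl groups may slow the catalyst. Fallback, setting out from 22 and 8 and coming back at 26: the aldol of step 12 is run with oxidative work-up but without LiBH4, giving the hydroxy enone F2. F2 is hydrogenated with the same cationic rhodium catalyst while C5 is still a ketone, so that only one allylic alcohol is present and the C6=C7 bond is a deactivated enone bond remote from the hydroxyl, giving the saturated hydroxy ketone F3. Narasaka–Prasad reduction of F3 (Et2BOMe, NaBH4, THF/MeOH, −78 °C) gives 26 directly.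

Step 9. What may go wrong: the reagent-controlled face selection may be insufficient or of the wrong sense, so that C7, and with it C8 after step 10, is formed as a mixture; addition to the hindered, Lewis-basic enal may be slow. Fallback, setting out from 17 and coming back at 20: an Evans syn-aldol reaction of 17 with commercial (4S)-4-benzyl-3-propanoyl-1,3-oxazolidin-2-one (Bu2BOTf, i-Pr2NEt, CH2Cl2, −78 → 0 °C), whose sense rests on the auxiliary, gives the imide aldol F4. Directed hydrogenation as in step 10 gives the saturated imide F5; LiSEt (EtSH, n-BuLi, THF, 0 °C) removes the auxiliary to give the S-ethyl thioester F6; Fukuyama coupling (EtZnI, PdCl2(PPh3)2, toluene, 23 °C), which leaves the pyranone carbonyl alone, gives ethyl ketone 20.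

**Further compounds**
F1 | step 12 | (2Z,4E,6S)-6-{6-[(2S,3S)-3-(tert-butyldimethylsilyloxy)pentan-2-yl]-3,5-dimethyl-4-oxo-4H-pyran-2-yl}-4-methyl-3-(trimethylsilyloxy)hepta-2,4-diene | C/C=C(\O[Si](C)(C)C)/C(C)=C/[C@H](C)c1oc([C@@H](C)[C@@H](O[Si](C)(C)C(C)(C)C)CC)c(C)c(=O)c1C
F2 | step 12 | (3R,4R,6E,8S)-8-{6-[(2S,3S)-3-(tert-butyldimethylsilyloxy)pentan-2-yl]-3,5-dimethyl-4-oxo-4H-pyran-2-yl}-2-(6-ethyl-3,5-dimethyl-4-oxo-4H-pyran-2-yl)-3-hydroxy-4,6-dimethylnona-1,6-dien-5-one | CCc1oc(C(=C)[C@H](O)[C@@H](C)C(=O)/C(C)=C/[C@H](C)c2oc([C@@H](C)[C@@H](O[Si](C)(C)C(C)(C)C)CC)c(C)c(=O)c2C)c(C)c(=O)c1C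
F3 | step 13 | (2R,3S,4R,6E,8S)-8-{6-[(2S,3S)-3-(tert-butyldimethylsilyloxy)pentan-2-yl]-3,5-dimethyl-4-oxo-4H-pyran-2-yl}-2-(6-ethyl-3,5-dimethyl-4-oxo-4H-pyran-2-yl)-3-hydroxy-4,6-dimethylnon-6-en-5-one | CCc1oc([C@H](C)[C@H](O)[C@@H](C)C(=O)/C(C)=C/[C@H](C)c2oc([C@@H](C)[C@@H](O[Si](C)(C)C(C)(C)C)CC)c(C)c(=O)c2C)c(C)c(=O)c1C
F4 | step 9 | (4S)-4-benzyl-3-[(2S,3S)-4-{6-[(2S,3S)-3-(tert-butyldimethylsilyloxy)pentan-2-yl]-3,5-dimethyl-4-oxo-4H-pyran-2-yl}-3-hydroxy-2-methylpent-4-enoyl]-1,3-oxazolidin-2-one | O=C1OC[C@H](Cc2ccccc2)N1C(=O)[C@@H](C)[C@H](O)C(=C)c1oc([C@@H](C)[C@@H](O[Si](C)(C)C(C)(C)C)CC)c(C)c(=O)c1C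
F5 | step 9 | (4S)-4-benzyl-3-[(2S,3R,4S)-4-{6-[(2S,3S)-3-(tert-butyldimethylsilyloxy)pentan-2-yl]-3,5-dimethyl-4-oxo-4H-pyran-2-yl}-3-hydroxy-2-methylpentanoyl]-1,3-oxazolidin-2-one | O=C1OC[C@H](Cc2ccccc2)N1C(=O)[C@@H](C)[C@H](O)[C@H](C)c1oc([C@@H](C)[C@@H](O[Si](C)(C)C(C)(C)C)CC)c(C)c(=O)c1C
F6 | step 9 | S-ethyl (2S,3R,4S)-4-{6-[(2S,3S)-3-(tert-butyldimethylsilyloxy)pentan-2-yl]-3,5-dimethyl-4-oxo-4H-pyran-2-yl}-3-hydroxy-2-methylpentanethioate | CCSC(=O)[C@@H](C)[C@H](O)[C@H](C)c1oc([C@@H](C)[C@@H](O[Si](C)(C)C(C)(C)C)CC)c(C)c(=O)c1C
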